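## Analysis of the target

The target is a 1,7-diarylheptanoid whose heptane carbons C2 and C6 are bridged by oxygen. Its single oxane ring (O1, C2–C6) carries a 4-hydroxy-3-methoxyphenyl (guaiacyl) group at C2, a hydroxyl at C4 and, at C6, a side chain C7(OH)–C8H2 ending in a 4-hydroxyphenyl ring. These target locants are used for all intermediates, open-chain ones included, while systematic names keep their own locants. There are four stereocentres, (2R,4R,6S,7R): the three ring substituents are all cis and so all equatorial in the chair, and the exocyclic carbinol C7 is anti to the C6 oxygen. Read as an open chain, the C4 and C6 oxygens are 1,3-anti and the C6 and C7 oxygens are 1,2-anti, while C2 becomes a stereocentre only when the ring is closed. The sensitive points are the two free phenols, the two secondary alcohols and above all the O1–C2 bond, a benzylic ether para to a free phenol that can ionise to a quinone methide under acid and can be hydrogenolysed. The difficulty lies less in the skeleton than in telling apart two similar phenolic rings and four oxygen functions, and in setting C2 relative to centres two and four ring atoms away. The strategy rests on one feature: C2 is the benzylic carbon para to the free hydroxyl of the guaiacyl ring, and its C–H bond is of the type that flavin-dependent 4-alkylphenol oxidases remove as hydride. If that C–H is oxidised in an open-chain precursor, the C6 hydroxyl is placed to capture the quinone methide at C2 and close the oxane through O1–C2.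

## Retrosynthetic reasoning

**17 to 16.** No skeletal bond is cut. The phenol of the C8 ring is masked as a benzyl ether, so that 16 has one free phenol only, the guaiacyl one. The mask sits on this ring because the preceding ring closure needs the guaiacyl phenol free and the other ring unable to form a quinone methide. The forward reaction is a hydrogenolysis that must cleave an aryl benzyl ether and spare the ring O1–C2 bond.

**16 to 14 through 15.** The O1–C2 bond is cut and C2 is returned to a methylene group, which gives open-chain triol 14. This bond is chosen over O1–C6 because C6 is an existing stereocentre that a substitution would put at risk, whereas C2 is the one carbon whose C–H bond is activated by the para-phenol. Cutting a ring C–C bond instead would leave C2 to be set in a separate operation. The gain is that ring and C2 disappear together and the remaining three stereocentres are acyclic carbinols that need no protection. Forward, the C2–H bond must be oxidised to quinone methide 15, and the C6 hydroxyl (not the C4 or C7 hydroxyl) must add to C2 on the face that places the aryl group equatorial.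

**14 to 13 to 12.** These are functional-group changes. The guaiacyl oxygen and O7 are carried as silyl ethers (13), and the C4 carbinol is traced back to a ketone (12). The C6 hydroxyl of 12 can then direct a 1,3-anti reduction, which is the reliable way to the C4/C6 relationship. Forward, hydride must be delivered intramolecularly from the C6 oxygen, and one desilylation must free both oxygens without touching the benzyl ether.

**12 to 7 and 11.** The C5–C6 bond is cut as an aldol. This divides the chain into two fragments of similar size, each carrying one aromatic ring and each coming from a cheap aromatic starting material, and it makes C6 the only stereocentre formed in the coupling. Cutting C3–C4 or C4–C5 on the ketone side would not put the new centre next to an existing one. Forward, silyl enol ether 11 must add to α-silyloxy aldehyde 7 without chelation, so that the C7 centre controls C6 in the Felkin (1,2-anti) sense.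

**7 to 6, 5, 4 and 1.** The aldehyde is an ester at a lower oxidation level (6), the silyl ether and the two benzyl groups are removed in thought (5, 4), and the C7 hydroxyl is exchanged for an amino group, which leads to D-tyrosine (1). The C7 centre thus comes from the chiral pool. Forward, the amino-to-hydroxyl exchange must proceed with retention.

**11 to 9 and 8.** The enol ether is the kinetic, methyl-side enolate of ketone 9 trapped on oxygen, and 9 is zingerone (8) with its phenol silylated. Forward, deprotonation must take place at the methyl group and not at C3.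

## Alternatives that were turned down

**Alternative 1:** C4–C5 and the C6–O bond are disconnected together, the C4 carbonyl and the C6 hydroxyl being carried as an isoxazoline.
- Forward: oxime A2 is oxidised in the flask to its nitrile oxide, which adds in a 1,3-dipolar cycloaddition to the terminal alkene of allylic silyl ether A3 and gives isoxazoline A1. N–O cleavage would release a β-hydroxy styryl ketone, the C6 hydroxyl would close the oxane by conjugate addition at C2, and the C4 ketone would be reduced.
- For it: the coupling is convergent, the regiochemistry of nitrile oxide addition to a monosubstituted alkene is dependable, and every step is known chemistry. On that last point it is stronger than the chosen route.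
- Against it: C6 is set only by the neighbouring C7 centre through the inside-alkoxy preference, a modest bias for an acyclic allylic silyl ether. The conjugated nitrile oxide tends to dimerise, and the hypochlorite oxidant can chlorinate the electron-rich ring. The N–O cleavage must spare a styrene and two benzyl ethers. After A1 the route still needs N–O cleavage, ring closure, ketone reduction and removal of three protecting groups.
- Comparison: the chosen route sets C6 by a Felkin-controlled aldol with a stronger bias, never carries a ketone in the ring, and forms ring, O1–C2 and C2 in one late step. What it gives up is precedent for that step.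

**Alternative 2:** Both bonds to C4 (C3–C4 and C4–C5) are cut, C4 becoming a dithiane acyl-anion linchpin.
- Forward: lithiated silyl dithiane A5 opens aryl oxirane A6 at its CH2 carbon. A 1,4-Brook rearrangement triggered by a polar additive moves silicon to the new C2 alkoxide and regenerates the dithiane anion, which opens epoxide A7 and gives A4 in one flask.
- For it: two C–C bonds are made in one operation, and C2, C6 and C7 all come from enantiopure epoxides, so no diastereoselective C–C bond formation is needed. In convergence it surpasses the chosen route.
- Against it: two enantiopure epoxides must be made first, and the electron-rich oxirane A6 is open to attack at its benzylic carbon and to ionisation. The C2 carbinol is built only to be given up, because closing O1–C2 means displacement at an electron-rich benzylic centre that will ionise rather than invert cleanly. The C4 ketone freed from the dithiane needs its own stereoselective reduction, and dithiane removal next to two electron-rich arenes is delicate. Three benzyl ethers must finally be hydrogenolysed beside the O1–C2 bond.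
- Comparison: it is clearly longer. The chosen route sets C4 by a directed reduction of an acyclic ketone, never makes a C2 carbinol, and has one benzyl ether to remove.

**Alternative 3:** The ring is disconnected across O1–C2 and C5–C6 as a hetero-Diels–Alder adduct.
- Forward: aldehyde 7 (the same compound as in the chosen route) and silyloxydiene A9 combine under a chiral tridentate Schiff-base chromium chloride catalyst, (ONO-Schiff base)CrCl with trivalent chromium. This gives cis-2,6-disubstituted dihydropyran A8, whose silyl enol ether would be hydrolysed to the C4 ketone and reduced by axial hydride delivery.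
- For it: the ring, two bonds and the C2/C6 cis relationship are formed in one catalyst-controlled step of an established reaction class. On reliability of the ring-forming step it is the strongest of the four plans and stronger than the chosen one.
- Against it: diene A9 must give up conjugation with its aryl group and is less electron-rich than the alkoxy dienes that suit this catalyst best. The catalyst must be matched to the C7 stereocentre of 7, and a mismatched pair is possible. The guaiacyl phenol must travel as a second benzyl ether, so two benzyl ethers, a silyl ether and a ketone stage remain after A8. The step count comes out about equal.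
- Comparison: the chosen route offers instead a ring closure at the final oxidation level on an unprotected triol, one redox operation fewer on the ring, and a precursor (14) that can also be cyclised by conventional chemical oxidation if the enzyme fails.

Key step: step 10

Assumption: a purified 4-alkylphenol oxidase of the vanillyl alcohol oxidase family (eugenol oxidase, or a variant with a widened substrate channel) is taken to be available; the enzyme named in step 10 stands for this class.

## Route

Step 1
Reactants: 1 D-tyrosine
Product: 4 (2R)-2-hydroxy-3-(4-hydroxyphenyl)propanoic acid, via diazonium carboxylate 2 (not isolated), via α-lactone 3 (not isolated)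
Conditions: NaNO2, 1 M aq. H2SO4, 0 °C → rt
Reagents that add atoms: water, O
Why: Diazotisation of the α-amino acid; the carboxylate displaces N2 from 2 with inversion to give α-lactone 3, which water opens at the α-carbon with a second inversion, so the (R) configuration should be retained in 4.

Step 2
Reactants: 4 (2R)-2-hydroxy-3-(4-hydroxyphenyl)propanoic acid
Product: 5 benzyl (2R)-3-[4-(benzyloxy)phenyl]-2-hydroxypropanoate
Conditions: BnBr (2.2 equiv), K2CO3, DMF, rt
Reagents that add atoms: benzyl bromide, BrCc1ccccc1
Why: Williamson etherification and carboxylate O-alkylation; carbonate ionises only the acid and the phenol, so both are benzylated while the secondary hydroxyl stays free and the stereocentre is untouched.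

Step 3
Reactants: 5 benzyl (2R)-3-[4-(benzyloxy)phenyl]-2-hydroxypropanoate
Product: 6 benzyl (2R)-3-[4-(benzyloxy)phenyl]-2-[(tert-butyldimethylsilyl)oxy]propanoate
Conditions: TBSCl, imidazole, DMF, rt
Reagents that add atoms: tert-butyldimethylsilyl chloride, CC(C)(C)[Si](C)(C)Cl
Why: Imidazole-promoted silylation of a secondary alcohol; the bulky, weakly coordinating TBS ether is chosen so that the later aldol runs without chelation.

Step 4
Reactants: 6 benzyl (2R)-3-[4-(benzyloxy)phenyl]-2-[(tert-butyldimethylsilyl)oxy]propanoate
Product: 7 (2R)-3-[4-(benzyloxy)phenyl]-2-[(tert-butyldimethylsilyl)oxy]propanal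
Conditions: i-Bu2AlH (1.1 equiv), CH2Cl2, −78 °C; MeOH, then aq. potassium sodium tartrate
Reagents that add atoms: none
Why: Partial reduction of an ester to the aldehyde with i-Bu2AlH at −78 °C, a dependable transformation for α-silyloxy esters; 7 is used at once because its α-stereocentre can epimerise on standing.

Step 5
Reactants: 8 zingerone
Product: 9 4-{4-[(tert-butyldimethylsilyl)oxy]-3-methoxyphenyl}butan-2-one
Conditions: TBSCl, imidazole, DMF, rt
Reagents that add atoms: tert-butyldimethylsilyl chloride, CC(C)(C)[Si](C)(C)Cl
Why: Silylation of the phenol; the aryl TBS ether tolerates the amide base and BF3 at low temperature and later falls to fluoride together with the secondary TBS ether.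

Step 6
Reactants: 9 4-{4-[(tert-butyldimethylsilyl)oxy]-3-methoxyphenyl}butan-2-one
Product: 11 tert-butyl(2-methoxy-4-{3-[(trimethylsilyl)oxy]but-3-en-1-yl}phenoxy)dimethylsilane, via lithium enolate 10 (not isolated)
Conditions: LiN(i-Pr)2, THF, −78 °C; Me3SiCl, −78 → 0 °C
Reagents that add atoms: chlorotrimethylsilane, C[Si](C)(C)Cl
Why: Kinetic deprotonation of the methyl ketone at the less hindered methyl group by the bulky amide base gives terminal enolate 10, which is silylated on oxygen; adding the ketone to excess base prevents enolate equilibration.

Step 7
Reactants: 7 (2R)-3-[4-(benzyloxy)phenyl]-2-[(tert-butyldimethylsilyl)oxy]propanal; 11 tert-butyl(2-methoxy-4-{3-[(trimethylsilyl)oxy]but-3-en-1-yl}phenoxy)dimethylsilane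
Product: 12 (5S,6R)-7-[4-(benzyloxy)phenyl]-6-[(tert-butyldimethylsilyl)oxy]-1-{4-[(tert-butyldimethylsilyl)oxy]-3-methoxyphenyl}-5-hydroxyheptan-3-one
Conditions: BF3·OEt2, CH2Cl2, −78 °C; aq. NaHCO3
Reagents that add atoms: none
Why: Mukaiyama aldol addition through an open transition state; BF3 is monodentate and the TBS ether does not chelate, so the polar Felkin–Anh arrangement exposes the si face of the aldehyde and the new carbinol centre C6 should form (S), anti to the C7 silyloxy group.

Step 8
Reactants: 12 (5S,6R)-7-[4-(benzyloxy)phenyl]-6-[(tert-butyldimethylsilyl)oxy]-1-{4-[(tert-butyldimethylsilyl)oxy]-3-methoxyphenyl}-5-hydroxyheptan-3-one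
Product: 13 (3R,5S,6R)-7-[4-(benzyloxy)phenyl]-6-[(tert-butyldimethylsilyl)oxy]-1-{4-[(tert-butyldimethylsilyl)oxy]-3-methoxyphenyl}heptane-3,5-diol
Conditions: Me4NBH(OAc)3, MeCN/AcOH (1:1), −30 °C
Reagents that add atoms: none
Why: Evans–Saksena reduction; hydride is delivered intramolecularly from boron bound to the C6 hydroxyl through a chair-like six-membered transition state, which should give the 1,3-anti diol and hence (R) at C4, while silyl and benzyl ethers are inert to the reagent.

Step 9
Reactants: 13 (3R,5S,6R)-7-[4-(benzyloxy)phenyl]-6-[(tert-butyldimethylsilyl)oxy]-1-{4-[(tert-butyldimethylsilyl)oxy]-3-methoxyphenyl}heptane-3,5-diol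
Product: 14 (3R,5S,6R)-7-[4-(benzyloxy)phenyl]-1-(4-hydroxy-3-methoxyphenyl)heptane-3,5,6-triol
Conditions: Bu4NF, AcOH, THF, 0 °C → rt
Reagents that add atoms: none
Why: Fluoride cleaves both the aryl and the secondary TBS ether; acetic acid buffers the phenoxide and alkoxides so that no silyl migration or base-induced side reaction is expected, and the benzyl ether is untouched.

Step 10
Reactants: 14 (3R,5S,6R)-7-[4-(benzyloxy)phenyl]-1-(4-hydroxy-3-methoxyphenyl)heptane-3,5,6-triol
Product: 16 (2R,4R,6S)-6-{(1R)-2-[4-(benzyloxy)phenyl]-1-hydroxyethyl}-2-(4-hydroxy-3-methoxyphenyl)oxan-4-ol, via p-quinone methide 15 (not isolated)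
Conditions: eugenol oxidase (FAD enzyme, Rhodococcus jostii RHA1), catalase, air, 50 mM potassium phosphate buffer pH 7.5, 10% DMSO, 25 °C
Reagents that add atoms: none
Why: Proposed new method: the phenolate of 14 should bind like the native guaiacyl substrates and pass the C2–H hydride to N5 of the flavin, giving enzyme-bound p-quinone methide 15, while O2 reoxidises the flavin and catalase removes the H2O2 formed. The C6 hydroxyl then adds to C2 of 15 in a 6-exo-trig 1,6-conjugate addition that restores the aromatic ring and forms O1–C2, which closes the oxane. The closest known reaction type is the enantioselective benzylic hydroxylation of 4-alkylphenols by vanillyl alcohol oxidase, where water adds to the same kind of enzyme-bound quinone methide; the chemical counterpart is DDQ-mediated oxidative benzylic etherification. The new centre C2 is controlled by the existing centres C4 and C6 through a chair-like transition state in which aryl, C4 hydroxyl and C6 side chain are all equatorial, which gives (2R), and this is the same sense in which the enzyme class delivers water, so substrate and catalyst should reinforce each other. Site selectivity is needed between the two benzylic CH2 groups C2 and C8 and is secured by the enzyme's demand for a free para-phenol, since the C8 ring is a benzyl ether. Among the three hydroxyls only the one on C6 gives a six-membered ring (the C4 hydroxyl would give an oxetane, the C7 hydroxyl an oxepane), so the triol needs no protection. The fates that compete for 15 are hydration at C2 and loss of a C3 proton to the styrene; the pendant hydroxyl is expected to win through its high effective molarity, and the (2R) product, like the (R)-alcohols this enzyme class leaves behind, should resist further oxidation.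

Step 11
Reactants: 16 (2R,4R,6S)-6-{(1R)-2-[4-(benzyloxy)phenyl]-1-hydroxyethyl}-2-(4-hydroxy-3-methoxyphenyl)oxan-4-ol
Product: 17 (2R,4R,6S)-6-[(1R)-1-hydroxy-2-(4-hydroxyphenyl)ethyl]-2-(4-hydroxy-3-methoxyphenyl)oxan-4-ol
Conditions: H2 (1 atm), 10% Pd/C, EtOAc, rt
Reagents that add atoms: none
Why: Catalytic hydrogenolysis of the aryl benzyl ether; under neutral conditions in EtOAc the phenolic O–CH2Ph bond should be cleaved much faster than the ring O1–C2 benzylic ether, and hydrogen uptake is stopped at one equivalent.

## Compound list

1 | D-tyrosine, (2R)-2-amino-3-(4-hydroxyphenyl)propanoic acid | N[C@H](Cc1ccc(O)cc1)C(=O)O | starting material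
2 | (2R)-2-diazonio-3-(4-hydroxyphenyl)propanoate (diazonium carboxylate) | N#[N+][C@H](Cc1ccc(O)cc1)C(=O)[O-] | intermediate (not isolated)
3 | (3S)-3-(4-hydroxybenzyl)oxiran-2-one (α-lactone) | O=C1O[C@H]1Cc1ccc(O)cc1 | intermediate (not isolated)
4 | (2R)-2-hydroxy-3-(4-hydroxyphenyl)propanoic acid | O[C@H](Cc1ccc(O)cc1)C(=O)O | intermediate
5 | benzyl (2R)-3-[4-(benzyloxy)phenyl]-2-hydroxypropanoate | O[C@H](Cc1ccc(OCc2ccccc2)cc1)C(=O)OCc1ccccc1 | intermediate
6 | benzyl (2R)-3-[4-(benzyloxy)phenyl]-2-[(tert-butyldimethylsilyl)oxy]propanoate | CC(C)(C)[Si](C)(C)O[C@H](Cc1ccc(OCc2ccccc2)cc1)C(=O)OCc1ccccc1 | intermediate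
7 | (2R)-3-[4-(benzyloxy)phenyl]-2-[(tert-butyldimethylsilyl)oxy]propanal | CC(C)(C)[Si](C)(C)O[C@H](Cc1ccc(OCc2ccccc2)cc1)C=O | intermediate
8 | zingerone, 4-(4-hydroxy-3-methoxyphenyl)butan-2-one | COc1cc(CCC(C)=O)ccc1O | starting material
9 | 4-{4-[(tert-butyldimethylsilyl)oxy]-3-methoxyphenyl}butan-2-one | COc1cc(CCC(C)=O)ccc1O[Si](C)(C)C(C)(C)C | intermediate
10 | lithium 4-{4-[(tert-butyldimethylsilyl)oxy]-3-methoxyphenyl}but-1-en-2-olate | COc1cc(CCC(=C)O[Li])ccc1O[Si](C)(C)C(C)(C)C | intermediate (not isolated)
11 | tert-butyl(2-methoxy-4-{3-[(trimethylsilyl)oxy]but-3-en-1-yl}phenoxy)dimethylsilane | COc1cc(CCC(=C)O[Si](C)(C)C)ccc1O[Si](C)(C)C(C)(C)C | intermediate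
12 | (5S,6R)-7-[4-(benzyloxy)phenyl]-6-[(tert-butyldimethylsilyl)oxy]-1-{4-[(tert-butyldimethylsilyl)oxy]-3-methoxyphenyl}-5-hydroxyheptan-3-one | COc1cc(CCC(=O)C[C@H](O)[C@H](O[Si](C)(C)C(C)(C)C)Cc2ccc(OCc3ccccc3)cc2)ccc1O[Si](C)(C)C(C)(C)C | intermediate
13 | (3R,5S,6R)-7-[4-(benzyloxy)phenyl]-6-[(tert-butyldimethylsilyl)oxy]-1-{4-[(tert-butyldimethylsilyl)oxy]-3-methoxyphenyl}heptane-3,5-diol | COc1cc(CC[C@@H](O)C[C@H](O)[C@H](O[Si](C)(C)C(C)(C)C)Cc2ccc(OCc3ccccc3)cc2)ccc1O[Si](C)(C)C(C)(C)C | intermediate
14 | (3R,5S,6R)-7-[4-(benzyloxy)phenyl]-1-(4-hydroxy-3-methoxyphenyl)heptane-3,5,6-triol | COc1cc(CC[C@@H](O)C[C@H](O)[C@H](O)Cc2ccc(OCc3ccccc3)cc2)ccc1O | intermediate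
15 | 4-{(3R,5S,6R)-7-[4-(benzyloxy)phenyl]-3,5,6-trihydroxyheptylidene}-2-methoxycyclohexa-2,5-dien-1-one (p-quinone methide) | COC1=CC(=CC[C@@H](O)C[C@H](O)[C@H](O)Cc2ccc(OCc3ccccc3)cc2)C=CC1=O | intermediate (not isolated)
16 | (2R,4R,6S)-6-{(1R)-2-[4-(benzyloxy)phenyl]-1-hydroxyethyl}-2-(4-hydroxy-3-methoxyphenyl)oxan-4-ol | COc1cc([C@H]2C[C@@H](O)C[C@@H]([C@H](O)Cc3ccc(OCc4ccccc4)cc3)O2)ccc1O | intermediate
17 | (2R,4R,6S)-6-[(1R)-1-hydroxy-2-(4-hydroxyphenyl)ethyl]-2-(4-hydroxy-3-methoxyphenyl)oxan-4-ol | COc1cc([C@H]2C[C@@H](O)C[C@@H]([C@H](O)Cc3ccc(O)cc3)O2)ccc1O | target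

## Step count and least certain steps

Total: 11 steps. Longest linear sequence: 9 steps (steps 1–4 and 7–11, from D-tyrosine); the ketone branch (steps 5 and 6) joins at step 7.

**Step 10 (key step, proposed new method).**
- What may go wrong: no productive binding, because the seven-carbon chain with its benzyloxyphenyl end is far longer than the native substrates and may not fit the channel to the flavin.
- If hydride transfer does occur, the quinone methide may partition towards proton loss at C3 (the path this enzyme class takes with propyl and longer side chains) or towards hydration at C2 instead of ring closure.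
- Further risks are over-oxidation of the product at its remaining C2–H bond and poor solubility of the lipophilic substrate in buffer.
- Fallback (known chemistry): triol 14 is oxidised chemically. One equivalent of DDQ in CH2Cl2/1,4-dioxane at 0 °C attacks the free guaiacol in preference to the aryl benzyl ether and generates the same p-quinone methide 15 in the flask, which the C6 hydroxyl traps. A trace of pyridinium p-toluenesulfonate then equilibrates the benzylic ether through reversible ring opening to the all-equatorial isomer. This is the quinone-methide cyclisation known from DDQ oxidations of 4-alkylphenols bearing a pendant hydroxyl. It sets out from 14 and returns to the route at 16 without any new isolated compound.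

**Step 7.**
- What may go wrong: poor facial selectivity, because the enol ether of a methyl ketone is a small nucleophile and the Felkin preference of an α-silyloxy aldehyde may not be high enough. Lewis-acid-induced enolisation of 7 may also erode the C7 configuration.
- Fallback: the stereocentre is set with reagent control in a boron aldol. Ketone 9 is enolised on its methyl side with (+)-Ipc2BCl and Et3N in Et2O at 0 °C to give the diisopinocampheylboron enolate F1. F1 is combined with aldehyde 7 at −78 °C and worked up oxidatively (H2O2, pH 7 buffer, MeOH).
- (+)-Ipc2BCl is the enantiomer expected to direct methyl-ketone enolates to the aldehyde si face, the face that Felkin control also prefers, so reagent and substrate bias should add up.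
- The fallback sets out from 9 and 7, returns at 12, and makes steps 6 and 7 unnecessary.

**Step 11.**
- What may go wrong: over-reduction, that is hydrogenolysis of the ring O1–C2 benzylic ether in competition with cleavage of the aryl benzyl ether, which would reopen the ring.
- Fallback: a non-reductive debenzylation. Compound 16 is acetylated (Ac2O, pyridine, DMAP) to the triacetate (2R,4R,6S)-2-[4-(acetyloxy)-3-methoxyphenyl]-6-{(1R)-1-(acetyloxy)-2-[4-(benzyloxy)phenyl]ethyl}oxan-4-yl acetate F2; the aryl acetate makes C2 less prone to ionise. BCl3 with pentamethylbenzene as cation scavenger in CH2Cl2 at −78 °C then removes the benzyl group and gives (2R,4R,6S)-2-[4-(acetyloxy)-3-methoxyphenyl]-6-[(1R)-1-(acetyloxy)-2-(4-hydroxyphenyl)ethyl]oxan-4-yl acetate F3. Methanolysis (K2CO3, MeOH) frees the three hydroxyls.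
- The fallback sets out from 16 and returns at 17.

**Step 4.**
- What may go wrong: over-reduction to the primary alcohol (the benzyloxide of the ester is a good leaving group) or epimerisation of the α-silyloxy aldehyde during work-up.
- Fallback: the ester is reduced completely with LiBH4 in THF at 0 °C to (2R)-3-[4-(benzyloxy)phenyl]-2-[(tert-butyldimethylsilyl)oxy]propan-1-ol F4. This is reoxidised under Parikh–Doering conditions (SO3·pyridine, DMSO, i-Pr2NEt, 0 °C), which are mild towards the α-stereocentre.
- The fallback sets out from 6 and returns at 7.

## Further compounds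

F0 | step 10 | none | none
F1 | step 7 | {[4-(4-{[tert-butyl(dimethyl)silyl]oxy}-3-methoxyphenyl)but-1-en-2-yl]oxy}bis[(1S,2R,3S,5S)-2,6,6-trimethylbicyclo[3.1.1]heptan-3-yl]borane | C=C(CCc1ccc(O[Si](C)(C)C(C)(C)C)c(OC)c1)OB([C@H]1C[C@H]2C[C@@H]([C@@H]1C)C2(C)C)[C@H]1C[C@H]2C[C@@H]([C@@H]1C)C2(C)C
F2 | step 11 | (2R,4R,6S)-2-[4-(acetyloxy)-3-methoxyphenyl]-6-{(1R)-1-(acetyloxy)-2-[4-(benzyloxy)phenyl]ethyl}oxan-4-yl acetate | COc1cc([C@H]2C[C@@H](OC(C)=O)C[C@@H]([C@H](OC(C)=O)Cc3ccc(OCc4ccccc4)cc3)O2)ccc1OC(C)=O
F3 | step 11 | (2R,4R,6S)-2-[4-(acetyloxy)-3-methoxyphenyl]-6-[(1R)-1-(acetyloxy)-2-(4-hydroxyphenyl)ethyl]oxan-4-yl acetate | COc1cc([C@H]2C[C@@H](OC(C)=O)C[C@@H]([C@H](OC(C)=O)Cc3ccc(O)cc3)O2)ccc1OC(C)=O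
F4 | step 4 | (2R)-3-[4-(benzyloxy)phenyl]-2-[(tert-butyldimethylsilyl)oxy]propan-1-ol | CC(C)(C)[Si](C)(C)O[C@H](Cc1ccc(OCc2ccccc2)cc1)CO
A1 | alternative 1 | (5S)-3-{(E)-2-[4-(benzyloxy)-3-methoxyphenyl]ethenyl}-5-{(1R)-2-[4-(benzyloxy)phenyl]-1-[(tert-butyldimethylsilyl)oxy]ethyl}-4,5-dihydro-1,2-oxazole | COc1cc(/C=C/C2=NO[C@@H](C2)[C@H](O[Si](C)(C)C(C)(C)C)Cc3ccc(OCc4ccccc4)cc3)ccc1OCc1ccccc1
A2 | alternative 1 | (2E)-3-[4-(benzyloxy)-3-methoxyphenyl]prop-2-enal oxime | COc1cc(/C=C/C=NO)ccc1OCc1ccccc1
A3 | alternative 1 | ({(2R)-1-[4-(benzyloxy)phenyl]but-3-en-2-yl}oxy)(tert-butyl)dimethylsilane | C=C[C@H](O[Si](C)(C)C(C)(C)C)Cc1ccc(OCc2ccccc2)cc1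
A4 | alternative 2 | (2S,3R)-3-(benzyloxy)-4-[4-(benzyloxy)phenyl]-1-(2-{(2S)-2-[4-(benzyloxy)-3-methoxyphenyl]-2-[(tert-butyldimethylsilyl)oxy]ethyl}-1,3-dithian-2-yl)butan-2-ol | COc1cc([C@@H](O[Si](C)(C)C(C)(C)C)CC2(C[C@H](O)[C@H](OCc3ccccc3)Cc3ccc(OCc4ccccc4)cc3)SCCCS2)ccc1OCc1ccccc1
A5 | alternative 2 | 2-(tert-butyldimethylsilyl)-1,3-dithiane | CC(C)(C)[Si](C)(C)C1SCCCS1
A6 | alternative 2 | (2R)-2-[4-(benzyloxy)-3-methoxyphenyl]oxirane | COc1cc([C@@H]2CO2)ccc1OCc1ccccc1
A7 | alternative 2 | (2S)-2-{(1R)-1-(benzyloxy)-2-[4-(benzyloxy)phenyl]ethyl}oxirane | C1O[C@@H]1[C@H](OCc1ccccc1)Cc1ccc(OCc2ccccc2)cc1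
A8 | alternative 3 | (2R,6S)-2-[4-(benzyloxy)-3-methoxyphenyl]-6-{(1R)-2-[4-(benzyloxy)phenyl]-1-[(tert-butyldimethylsilyl)oxy]ethyl}-4-[(triethylsilyl)oxy]-5,6-dihydro-2H-pyran | COc1cc([C@H]2C=C(O[Si](CC)(CC)CC)C[C@@H]([C@H](O[Si](C)(C)C(C)(C)C)Cc3ccc(OCc4ccccc4)cc3)O2)ccc1OCc1ccccc1
A9 | alternative 3 | ({(3E)-4-[4-(benzyloxy)-3-methoxyphenyl]buta-1,3-dien-2-yl}oxy)triethylsilane | COc1cc(/C=C/C(=C)O[Si](CC)(CC)CC)ccc1OCc1ccccc1
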